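Start from the west run, which is the very flask asked about followed to 60.0 min, and count turnovers in it, as fractions of the substrate charged, before trying any rate law.

- west: substrate 35 mM; partner 52.5 mM; transfer agent 1.75 mM; initiator 4.6 mM; the very flask that is asked about, followed so far
- flask: substrate 35 mM; partner 52.5 mM; transfer agent 1.75 mM; initiator 4.6 mM; time 2.5 h

west run (percent of the substrate charged)

| time / min | substrate / % | target / % |
|---|---|---|
| 5.00 | 98.9 | 0 |
| 12.0 | 98.7 | 0.7 |
| 25.0 | 97.2 | 1.0 |
| 60.0 | 93.6 | 1.4 |

(standard deviation of a reading: 0.3 percentage points)

- percentages count the substrate that a species holds: one ended chains A counts as two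
- steps under discussion: partner + first chain carrier -> target + second chain carrier; transfer agent + first chain carrier -> side product + idle radical; 2 first chain carrier -> ended chains A; 2 second chain carrier -> ended chains B; substrate + second chain carrier -> released group + first chain carrier; 2 idle radical -> ended radicals; substrate -> decomposition product; partner -> decomposed reagent; substrate + initiating radical -> capped initiator + first chain carrier; initiator -> 2 initiating radical

* amount of substrate in percent of the substrate charged, at 30 min, 80 min and 2.5 h

At the last reading, set the target against the substrate lost:

target 1.4% over substrate lost 6.40% gives 0.219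

Call this number the turnover share: the part of the lost substrate that has come out as target. A value of one would mean a running chain, with each substrate lost passing through to target. The west run reads below that, so these readings show no long chain, though a short one stays open; take the straight line that follows as an assumption of this reckoning, which the share does not prove:

loss 0.0640 h⁻¹ of the charge, so substrate 96.8% at 30 min, 91.5% at 80 min, 84.0% at 2.5 h

Now test whether one number is enough. The share reads 0.357 at 25.0 min, but 0.111 over the stretch after it. With a scatter of 0.3 percentage points this is a hint and no more, yet it points away from one, so commit to the line and watch for a bend once the transfer agent, charged at 5.00% of the substrate, has gone.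

The forecast gives 96.8%, 82% and 35%, expecting that “the chain is released and loss should accelerate several-fold”.

The flask gives 96.8%, 92.3% and 84.1%.

    partner + first chain carrier → target + second chain carrier (k = 13900 M⁻¹ s⁻¹)
    transfer agent + first chain carrier → side product + idle radical (kL = 6.28 × 10⁵ M⁻¹ s⁻¹)
    2 first chain carrier → ended chains A (k = 1.10 × 10⁸ M⁻¹ s⁻¹)
    2 second chain carrier → ended chains B (k = 1.60 × 10⁸ M⁻¹ s⁻¹)
    substrate + second chain carrier → released group + first chain carrier (k = 14800 M⁻¹ s⁻¹)
    2 idle radical → ended radicals (k = 2.00 × 10⁷ M⁻¹ s⁻¹)
    substrate → decomposition product (k = 2.18 × 10⁻⁶ s⁻¹)
    partner → decomposed reagent (k = 5.61 × 10⁻⁴ s⁻¹)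
    substrate + initiating radical → capped initiator + first chain carrier (k = 2.57 × 10⁶ M⁻¹ s⁻¹)
    initiator → 2 initiating radical (k = 4.14 × 10⁻⁵ s⁻¹)

Watch the partner as well as the transfer agent. At 2.50 h the flask holds 0% of its transfer agent and 0.0826% of its partner, 1.44 equiv having gone to decomposed reagent, and the turnover share stands at 0.373, still below one. The substrate stays up through two steps acting together, the decay of the partner and the interception of the first chain carrier by the transfer agent: the same flask keeps 14.6% of its substrate without the decay and 31.0% without the interception.

All runs are simulated for substances that don't exist, noise included.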